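In the earlier runs target plus substrate stays at the charge within the scatter, 101% at the last larch reading, so I take each turnover of the catalyst to turn one substrate and one reagent into one target. That gives me a quantity to carry, the turnover ceiling N, which is the reagent charge divided by the catalyst charge, and I hold each flask's turnover count against it.

| flask | substrate | reagent | free catalyst | temperature | remark | time |
|---|---|---|---|---|---|---|
| larch | 0.79 M | 1.1 equiv | 0.32 mol% | 108 °C | run made earlier |  |
| oak | 0.79 M | 2.3 equiv | 0.32 mol% | 124 °C | run made earlier |  |
| winter | 0.79 M | 1.60 equiv | 0.32 mol% |  | at 100 °C throughout | 1.0 h |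
| dawn | 0.79 M | 0.800 equiv | 0.32 mol% |  | at 100 °C until 30 min, from then on at 130 °C | 1.0 h |

- larch (time / min: target / %, substrate / %): 5.00: 6.3, 94.3; 12.0: 13.1, 86.0; 25.0: 25.9, 74.7; 60.0: 53.9, 46.8
- oak (time / min: target / %, substrate / %): 5.00: 14.9, 85.5; 10.0: 27.2, 72.7; 15.0: 39.3, 60.8; 20.0: 48.7, 51.2

(each reading ± 0.5 percentage points)

- the earlier runs were read with a standard deviation of 0.5 percentage points

- which of the two ends with the higher amount of target, in percent of the substrate charged ("neither" if they lie within 2 percentage points) (winter / dawn / neither)
- target at the end, in percent of the substrate charged, winter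
- target at the end, in percent of the substrate charged, dawn

Writing 250 for N in dawn and 500 for N in winter, I look first at the nearest simulated run, larch. Its last reading counts 168 turnovers against a ceiling of 344, half of it, and its substrate still falls first order, with rate constant k of 0.0127 min⁻¹. So reagent does not show in the rate over that stretch, though larch says nothing about the last of the reagent. Oak gives 0.0335 min⁻¹, and the pair gives an activation energy of 76.5 kJ mol⁻¹, which puts k at 0.00754 min⁻¹ at 100 °C and 0.0473 min⁻¹ at 130 °C.

Unhindered, winter asks for 114 turnovers, a quarter of its ceiling, so winter is short of time and I commit to 36.4%. Dawn asks for 252 turnovers, about the same as its ceiling, so reagent, the limiting reagent here, is what dawn runs into, and I put dawn just under 80.0%, ahead of winter.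

The forecast says dawn, with winter at 36% (32% to 41%) and dawn at 73% (63% to 80%), in its words “As reagent runs out, the rate should sag”.

The flasks give 36.8% for winter and 72.4% for dawn, so dawn ends higher.

    reagent + free catalyst → catalyst intermediate A (k = 19.0 M⁻¹ min⁻¹, Ea = 79.0 kJ mol⁻¹)
    catalyst intermediate A → by-product + catalyst intermediate B (k = 11.0 min⁻¹, Ea = 102 kJ mol⁻¹)
    substrate + catalyst intermediate B ⇌ catalyst intermediate C (K = 2.70 M⁻¹, k = 7.30 M⁻¹ min⁻¹, Ea = 49.0 kJ mol⁻¹, ΔH = 25.0 kJ mol⁻¹)
    catalyst intermediate C → free catalyst + target (k = 10.0 min⁻¹, Ea = 103 kJ mol⁻¹)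
    target → over-reaction product (k = 3.20 × 10⁻⁵ min⁻¹, Ea = 129 kJ mol⁻¹)
    2 catalyst intermediate C → spent catalyst (k = 2.10 M⁻¹ min⁻¹, Ea = 65.0 kJ mol⁻¹)
    (constants at 100 °C)

At 1.0 h dawn has made 229 turnovers of its ceiling of 250, counting target and over-reaction product together, with 8.0% of its reagent still unbound, and target is being made 16.2 times faster than it is used up. The neighbour of dawn charged with 0.8 mol% of free catalyst has a ceiling of 100 and ends at 100 turnovers, counted the same way, with 0% of its reagent left, 1.56% of over-reaction product and 78.4% of target.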